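(The runs were generated by integration on assumed constants.)

What the gamma run left over at 120 s, by difference, was 69.5% of its charge, which I took as starting complex.

| flask | starting complex | incoming ligand | leaving ligand | remark | time |
|---|---|---|---|---|---|
| gamma | 0.064 M | 0.048 M | 0.48 M | run made earlier |  |
| Saturday's | 0.096 M | 0.0480 M | 0.480 M |  | 6.0 min |
| Sunday's | 0.096 M | 0.0768 M | 0.480 M |  | 6.0 min |
| Wednesday's | 0.096 M | 0.115 M | 0.480 M |  | 6.0 min |

gamma run (percent of the starting complex charged)

| time / s | complex with two exchanged / % | complex with one exchanged / % |
|---|---|---|
| 12.0 | 0.5 | 19.6 |
| 30.0 | 1.4 | 22.5 |
| 60.0 | 1.8 | 25.2 |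
| 90.0 | 1.9 | 26.9 |
| 120 | 2.1 | 28.4 |

(readings scatter by 0.5 percentage points)

- a reading or a percentage of complex with one exchanged counts all its forms, free or not
- no earlier run changes the charge of incoming ligand; that part of a forecast is a guess

1. final complex with two exchanged, as a percentage of the starting complex charged, for each flask in turn (Saturday's, Sunday's, Wednesday's)

The first exchange has the balance quotient [complex with one exchanged][leaving ligand]/([starting complex][incoming ligand]), and the second has [complex with two exchanged][leaving ligand]/([complex with one exchanged][incoming ligand]). If both steps stay near balance, dividing the second by the first removes [incoming ligand], [leaving ligand] and with them the clock. What remains is [complex with two exchanged][starting complex] over [complex with one exchanged] squared. The gamma run read 0.181 for this at 120 s and 0.207 at 60.0 s. I called it the exchange quotient, a disproportionation quotient, and it is rough, since a reading of 2.1% scatters by 0.5 percentage points.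

Next I needed the incoming ligand placed in the two visible complexes. The gamma run had placed 43.5% of its charge at 120 s and was still rising, so I guessed 0.7 at 6.0 min for each flask, as no earlier run changes that charge. As shares of the starting complex, this gave s of 35.0%, 56.0% and 83.9%. Calling the share of complex with two exchanged b, I set complex with one exchanged to s minus twice b, and starting complex to one minus s plus b. The quotient then gave b as 2.44%, 6.57% and 15.7%.

The forecast stood lower than my reckoning, at 1.6%, 3.2% and 6.5%, with the caution “The dependence on ligand charge is a guess”.

The flasks gave 2.48%, 7.23% and 16.7%.

    starting complex + incoming ligand ⇌ leaving ligand + complex with one exchanged (K = 4.40, k = 1.00 M⁻¹ s⁻¹)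
    complex with one exchanged + incoming ligand ⇌ leaving ligand + complex with two exchanged (K = 1.20, k = 0.0850 M⁻¹ s⁻¹)
    leaving ligand → by-product carried off (k = 0.00780 s⁻¹)
    complex with one exchanged ⇌ isomer of the product (K = 0.350, k = 0.0820 s⁻¹)
    starting complex + complex with one exchanged ⇌ idle adduct, settled at all times (K = 5.20 M⁻¹)

Reforged on end states, with complex with one exchanged counted in all its forms and the remainder taken by difference as in the gamma reading of 0.181, the exchange quotient was 0.164 in Saturday's flask, lower than that reading, and 0.298 in Wednesday's, higher than it. In Saturday's flask at 1.41 min, the forward rate of the first step used incoming ligand at 43 times that of the second. At 6.00 min in Saturday's flask, the first step's relaxation half-life, both ways together, was 0.173 min, shorter than the forward half-life of starting complex, 2.6 min.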